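The data are simulated with made-up constants.

Slowness is what these flasks show first: after a quick start Z goes on falling slowly, and I want the part of it reacted at 5.0 min.

| flask | Z | L | remark | time |
|---|---|---|---|---|
| dawn | 1.6 M | 1.4 M | run made earlier |  |
| winter | 1.6 M | 2.3 M | run made earlier |  |
| dusk | 1.6 M | 2.9 M | run made earlier |  |
| Wednesday's | 1.6 M | 1.60 M |  | 5.0 min |
| Thursday's | 1.6 M | 2.70 M |  | 5.0 min |
| Sunday's | 1.6 M | 2.10 M |  | 5.0 min |

| run | time / min | Z / % | Q / % |
|---|---|---|---|
| dawn | 0.417 | 80.8 | 15.8 |
| dawn | 0.833 | 77.7 | 18.5 |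
| dawn | 1.33 | 76.7 | 17.0 |
| dawn | 2.50 | 72.6 | 18.3 |
| dawn | 5.00 | 68.0 | 21.5 |
| winter | 1.00 | 65.7 | 23.4 |
| winter | 2.00 | 62.5 | 23.8 |
| winter | 3.00 | 58.0 | 23.8 |
| winter | 4.00 | 55.3 | 25.1 |
| winter | 5.00 | 53.6 | 24.5 |
| dusk | 1.00 | 60.2 | 24.7 |
| dusk | 2.00 | 53.7 | 25.4 |
| dusk | 3.00 | 52.3 | 25.6 |
| dusk | 4.00 | 47.0 | 26.2 |
| dusk | 5.00 | 46.2 | 25.4 |

(readings scatter by 1 percentage point)

- what is said of X includes D
- D is a solid; its amount is given per volume of the solution
- candidate steps: Z + L -> X + Q; L + X <-> J; L + Q -> E; L <-> G; D <-> X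

1. part of the Z that has reacted at the end, Wednesday's
2. part of the Z that has reacted at the end, Thursday's
3. part of the Z that has reacted at the end, Sunday's
4. what raising the concentration of L from its lowest to its highest value here does to the part of the Z that has reacted (changes below 5 percentage points count as none) (it rises / it falls / no change)

The readings form a ladder. On the fastest rung, the dawn run has lost 19.2% of its Z by 0.417 min. On the next rung Q stops climbing: the winter run reads 23.4% at 1.00 min and 24.5% at 5.00 min, with a scatter of 1 percentage point. On the slowest rung Z creeps, and the dawn run loses 9.7 points between 0.833 min and 5.00 min. Since the winter run's Q moves by 1.1 points between those times while its Z falls by 12 points, I count the missing Q as E.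

So I ask what the end state must be, taking L as the limiting reagent. Each reacted Z takes one L, I assume its X takes another into J, and each Q lost to E takes a further one. If c is the part of Z reacted and q the part left as Q, then the L price, the L spent per Z reacted, is 3 − q/c. From the dawn readings at 5.00 min I read it as 2.33. Price times charged [Z] times c gives 1.19 M spent of 1.4 M, leaving 14.9% of the charge, which I suppose sits as G or free L.

Holding price and held share from the nearest run, I scale with the charge of L. That gives 36.6% for Wednesday's, 42.4% for Sunday's and 50.1% for Thursday's.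

The forecast says 35.5%, 43.5% and 51.5% for these flasks, and it rises, on the ground that “a gently curved interpolation is sound”. My Wednesday's figure stands above it and my Thursday's below it.

The flasks give 34.1% for Wednesday's, 42.7% for Sunday's and 52.0% for Thursday's. Across the range of L the outcome is: it rises, by 18 points.

    Z + L → X + Q (k = 0.0191 L mol⁻¹ s⁻¹)
    L + X ⇌ J, settled at all times (K = 3660 L mol⁻¹)
    L + Q → E (k = 0.0373 L mol⁻¹ s⁻¹)
    L ⇌ G (K = 9.00, k = 0.0631 s⁻¹)
    D ⇌ X, rate k5*(cs5 - [X]) while solid is left; crystals form when [X] > cs5 (solubility = 0.710 M, k = 0.675 s⁻¹)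

Wednesday's state at 5.00 min gives a price of 2.33. The neighbour is Wednesday's flask with Z cut to 0.40 M, so L stands at 4.00 equiv. By the same time it has reacted 59.6% of its Z and keeps 24.5% as Q, so its price is 2.59, higher than Wednesday's. That spends 0.616 M of 1.60 M and leaves 0.984 M, and the neighbour holds 0.897 M of G and 0.0871 M of free L.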